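**Retrosynthetic overview**

1. The lactol comes from δ-lactone 34 (i-Bu2AlH), the right-hand C(CH3)OH from ketone 32 (MeCeCl2), and the CH2CH2 bridge from an aldol condensation/conjugate reduction that joins silyl enol ether 14 (right half) to aldehyde 28 (left half).
2. Enabling feature (chromane numbering of the right-hand bicycle): the carbocycle C4a–C5–C6–C7–C8–C8a carries oxygen at C6 and C8a, para to each other, with quaternary C4a between C5 and C8a. C6 is therefore a masked ketone, i.e. a 2-silyloxy diene C7=C6–C5=C4a, and C8=C8a is an enone whose carbonyl is the future lactol carbon C2, already tied to C4a through C3–C4. An enantioselective intramolecular Diels–Alder reaction of trienone 9 forms C7–C8 and C4a–C8a.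
3. The cycloadduct's temporary cyclopentanone is cut at C2–C8a by autoxidation (C8a becomes a ketone, C2 an acid). Hydride then sets C8a, and the ring is re-closed through oxygen as the trans-fused δ-lactone; the regio-defined silyl enol ether from the cycloaddition survives as the nucleophile for the union.
4. Left half (azulene numbering): Johnson–Claisen rearrangement (side chain, ring alkene, 1,3-chirality transfer) ⇐ CBS reduction ⇐ SmI2 ketyl–olefin cyclisation (cyclopentanol, cis fusion) ⇐ one-carbon ring expansion ⇐ Cu-catalysed asymmetric conjugate addition to a cyclohexadienone.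
5. Ring order: right-hand carbocycle plus temporary cyclopentanone (step 7), oxane (step 9); left-hand seven-membered ring (step 12), cyclopentane (step 14).

Key step: step 7

Remark on the chemistry: the lactol is an equilibrating pair of anomers; the anomer drawn in the target (equatorial OH) is taken as the one isolated.

**Right half**

Step 1
Reactants: 1 pent-4-yn-1-ol
Product: 3 (4E)-5-iodo-4-methylpent-4-en-1-ol, via alkenylalane 2 (not isolated)
Conditions: Me3Al, Cp2ZrCl2 (25 mol%), CH2Cl2, 0 °C to rt; then I2, THF, −30 to 0 °C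
Reagents that add atoms: trimethylaluminium, C[Al](C)C; iodine, II
Why: Zirconium-catalysed carboalumination adds CH3 and Al syn across the terminal alkyne (methyl to the internal carbon) and iodinolysis proceeds with retention, which fixes the E geometry that later puts the tether on the outside of the diene.

Step 2
Reactants: 3 (4E)-5-iodo-4-methylpent-4-en-1-ol
Product: 5 (3E)-7-hydroxy-4-methylhept-3-en-2-one, via ethoxy diene 4 (not isolated)
Conditions: Bu3SnC(OEt)=CH2, Pd(PPh3)4 (5 mol%), DMF, 60 °C; then 0.5 M HCl, THF, 0 °C, short contact time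
Reagents that add atoms: tributyl(1-ethoxyvinyl)stannane, CCCC[Sn](CCCC)(CCCC)C(=C)OCC; water, O
Why: Stille coupling with retention of alkene geometry gives the 2-ethoxy diene, whose enol ether is hydrolysed by cold dilute acid to the methyl enone while the free alcohol is tolerated.

Step 3
Reactants: 5 (3E)-7-hydroxy-4-methylhept-3-en-2-one
Product: 6 (4E)-4-methyl-6-oxohept-4-enoic acid
Conditions: TEMPO (10 mol%), PhI(OAc)2 (2.2 equiv), MeCN/H2O, rt
Reagents that add atoms: water, O
Why: Nitroxyl-catalysed oxidation takes the primary alcohol to the acid under conditions that leave the trisubstituted enone and its geometry untouched.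

Step 4
Reactants: 6 (4E)-4-methyl-6-oxohept-4-enoic acid
Product: 7 (4E)-N-methoxy-N,4-dimethyl-6-oxohept-4-enamide
Conditions: MeNHOMe·HCl, EDC·HCl, i-Pr2NEt, CH2Cl2, 0 °C to rt
Reagents that add atoms: N,O-dimethylhydroxylamine hydrochloride, CNOC.Cl
Why: Carbodiimide amide coupling gives the Weinreb amide, the acyl donor that allows a clean single addition of a vinyl Grignard reagent in step 6.

Step 5
Reactants: 7 (4E)-N-methoxy-N,4-dimethyl-6-oxohept-4-enamide
Product: 8 (4E)-N-methoxy-N,4-dimethyl-6-[tri(propan-2-yl)silyloxy]hepta-4,6-dienamide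
Conditions: TIPSOTf (1.2 equiv), Et3N, CH2Cl2, −78 to 0 °C
Reagents that add atoms: triisopropylsilyl trifluoromethanesulfonate, CC(C)[Si](C(C)C)(C(C)C)OS(=O)(=O)C(F)(F)F
Why: Soft enolisation of the methyl enone removes a proton of the CH3 group and gives the cross-conjugated 2-silyloxy diene with the E alkene unchanged; the bulky silyl group is chosen to survive the acidic catalyst of step 7.

Step 6
Reactants: 8 (4E)-N-methoxy-N,4-dimethyl-6-[tri(propan-2-yl)silyloxy]hepta-4,6-dienamide
Product: 9 (6E)-6-methyl-8-[tri(propan-2-yl)silyloxy]nona-1,6,8-trien-3-one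
Conditions: CH2=CHMgBr, THF, −78 to −30 °C; cold aq. NaH2PO4 quench at −78 °C, cold extraction, used at once
Reagents that add atoms: vinylmagnesium bromide, C=C[Mg]Br
Why: Weinreb ketone synthesis, in which the chelated tetrahedral adduct prevents over-addition; the cold buffered quench avoids conjugate addition of the liberated hydroxylamine and premature uncatalysed cycloaddition.

Step 7
Reactants: 9 (6E)-6-methyl-8-[tri(propan-2-yl)silyloxy]nona-1,6,8-trien-3-one
Product: 10 (3aS,7aR)-3a-methyl-5-[tri(propan-2-yl)silyloxy]-2,3,3a,6,7,7a-hexahydro-1H-inden-1-one (cis-fused)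
Conditions: (S)-B-(o-tolyl) CBS-oxazaborolidine (20 mol%), Tf2NH (18 mol%), CH2Cl2, −78 to −40 °C
Reagents that add atoms: none
Why: Proposed new method: the N-protonated oxazaborolidine binds the enone carbonyl and lowers its LUMO, and the tethered 2-silyloxy diene adds in a concerted, asynchronous [4+2] in which the bond from the unsubstituted diene terminus to the enone β-carbon leads and the bond from the enone α-carbon to the fully substituted diene terminus follows; the closest known reactions are the oxazaborolidinium-catalysed intermolecular Diels–Alder additions of 2-(triisopropylsilyloxy)buta-1,3-diene to enones, the same catalyst class in enantioselective intramolecular Diels–Alder reactions of trienals, and the uncatalysed cyclisation of nona-1,6,8-trien-3-ones. The six-membered ring closes by the cycloaddition itself and the five-membered ring as the three-atom tether ring of a type 1 intramolecular Diels–Alder reaction, giving the fused bicyclo[4.3.0] skeleton. The quaternary carbon is set by the catalyst-shielded face of the dienophile together with the E diene geometry (tether outside, methyl inside) and the endo placement of the tether carbonyl, with the catalyst enantiomer assigned by analogy with the intermolecular enone additions and its antipode used if the sense proves opposite; the ring-fusion CH is set cis by the same endo transition state and is erased in step 8. The step needs enantioselectivity (catalyst, low temperature against the uncatalysed background) and a high cis/trans ratio, because a trans adduct formed on the same dienophile face would give the antipode of 12 once the ring-fusion CH is erased, so any trans isomer is removed by chromatography; regiochemistry is fixed by the tether and the triisopropylsilyl group keeps the enol ether intact.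

Step 8
Reactants: 10 (3aS,7aR)-3a-methyl-5-[tri(propan-2-yl)silyloxy]-2,3,3a,6,7,7a-hexahydro-1H-inden-1-one
Product: 12 3-[(1S)-1-methyl-6-oxo-3-[tri(propan-2-yl)silyloxy]cyclohex-2-en-1-yl]propanoic acid, via hydroperoxide 11 (not isolated)
Conditions: KOt-Bu (2.5 equiv), O2 (1 atm), t-BuOH/DME, −25 to 0 °C; then aq. NaH2PO4 to pH 5
Reagents that add atoms: dioxygen, O=O
Why: Base-promoted autoxidative cleavage of an α-branched cycloalkanone: the ring-fusion enolate is oxygenated to the tertiary α-hydroperoxide, which fragments to ketone plus carboxylate, so both ring-fusion epimers converge on 12, and the hindered silyl enol ether is inert to triplet oxygen.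

Step 9
Reactants: 12 3-[(1S)-1-methyl-6-oxo-3-[tri(propan-2-yl)silyloxy]cyclohex-2-en-1-yl]propanoic acid
Product: 14 (4aS,8aS)-4a-methyl-6-[tri(propan-2-yl)silyloxy]-3,4,4a,7,8,8a-hexahydro-2H-chromen-2-one (trans-fused), via hydroxy acid 13 (not isolated)
Conditions: NaBH4, MeOH/THF, −20 °C, aq. NaH2PO4 work-up; then EDC·HCl, DMAP (cat.), CH2Cl2, 0 °C to rt
Reagents that add atoms: none
Why: Hydride adds to the ketone from the face opposite the neighbouring quaternary methyl (as in borohydride reductions of ketones next to an angular methyl), giving the equatorial alcohol cis to that methyl, and carbodiimide lactonisation closes the trans-fused δ-lactone without acid.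

**Left half**

Step 10
Reactants: 15 2,4,4-trimethylcyclohex-2-en-1-one
Product: 16 2,4,4-trimethylcyclohexa-2,5-dien-1-one
Conditions: DDQ (1.3 equiv), TsOH (cat.), 1,4-dioxane, reflux
Reagents that add atoms: none
Why: Quinone dehydrogenation of the enone at its saturated α',β' positions (as for steroidal 4-en-3-ones) gives the cross-conjugated dienone, the quaternary carbon excluding aromatisation.

Step 11
Reactants: 16 2,4,4-trimethylcyclohexa-2,5-dien-1-one
Product: 18 trimethyl{[(3S)-4,4,6-trimethyl-3-[2-(2-methyl-1,3-dioxolan-2-yl)ethyl]cyclohexa-1,5-dien-1-yl]oxy}silane, via zinc enolate 17 (not isolated)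
Conditions: R2Zn [R = 2-(2-methyl-1,3-dioxolan-2-yl)ethyl; from RBr, Mg, THF; ZnCl2 (0.5 equiv); 1,4-dioxane, filtration], Cu(OTf)2 (2 mol%), (R,S,S)-O,O'-(1,1'-binaphthalene-2,2'-diyl) N,N-bis(1-phenylethyl)phosphoramidite (4 mol%), toluene, −30 °C; then TMSOTf, −30 to 0 °C
Reagents that add atoms: bis[2-(2-methyl-1,3-dioxolan-2-yl)ethyl]zinc (made in the flask), CC1(CC[Zn]CCC2(C)OCCO2)OCCO1; trimethylsilyl trifluoromethanesulfonate, C[Si](C)(C)OS(=O)(=O)C(F)(F)F
Why: Copper–phosphoramidite-catalysed asymmetric conjugate addition of a dialkylzinc to a 4,4-disubstituted cyclohexadienone occurs at the unsubstituted enone arm, the ligand setting the new centre (sense assigned by analogy with cyclohex-2-enone, the antipode of the ligand that gives (S)-3-ethylcyclohexanone being used), and silylation of the zinc enolate fixes the enol ether regiochemistry.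

Step 12
Reactants: 18 trimethyl{[(3S)-4,4,6-trimethyl-3-[2-(2-methyl-1,3-dioxolan-2-yl)ethyl]cyclohexa-1,5-dien-1-yl]oxy}silane
Product: 21 (5S)-2,4,4-trimethyl-5-[2-(2-methyl-1,3-dioxolan-2-yl)ethyl]cyclohepta-2,6-dien-1-one, via siloxycyclopropane 19 (not isolated), via chloro ketone 20 (not isolated)
Conditions: Et2Zn, CH2I2, toluene, 0 °C to rt; then FeCl3, DMF, 0 °C to rt; then NaOAc, MeOH, reflux
Reagents that add atoms: diiodomethane, ICI
Why: Saegusa–Ito one-carbon ring expansion: Simmons–Smith cyclopropanation of the electron-rich enol ether double bond, FeCl3 oxidative opening of the internal cyclopropane bond to the ring-enlarged β-chloro ketone, and elimination to the cross-conjugated cycloheptadienone, with the stereocentre untouched.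

Step 13
Reactants: 21 (5S)-2,4,4-trimethyl-5-[2-(2-methyl-1,3-dioxolan-2-yl)ethyl]cyclohepta-2,6-dien-1-one
Product: 22 (5S)-2,4,4-trimethyl-5-(3-oxobutyl)cyclohepta-2,6-dien-1-one
Conditions: PPTS (cat.), acetone/H2O, 50 °C
Reagents that add atoms: water, O
Why: Acid-catalysed acetal hydrolysis frees the methyl ketone without affecting the dienone.

Step 14
Reactants: 22 (5S)-2,4,4-trimethyl-5-(3-oxobutyl)cyclohepta-2,6-dien-1-one
Product: 23 (1S,3aS,8aS)-1-hydroxy-1,4,4,6-tetramethyl-2,3,3a,4,8,8a-hexahydroazulen-7(1H)-one (cis-fused)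
Conditions: SmI2 (2.5 equiv), HMPA, t-BuOH (2 equiv), THF, −78 °C
Reagents that add atoms: none
Why: SmI2 ketyl–olefin reductive cyclisation (5-exo onto the β-carbon of the disubstituted enone arm): the tether on the adjacent ring carbon favours cis fusion, and the samarium-bound oxygen turns away from the acceptor so that OH ends trans to the ring CH2 that carries the enolate, the usual outcome of such cyclisations; protonation of the dienolate restores the α-methyl enone.

Step 15
Reactants: 23 (1S,3aS,8aS)-1-hydroxy-1,4,4,6-tetramethyl-2,3,3a,4,8,8a-hexahydroazulen-7(1H)-one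
Product: 24 (1S,3aS,8aS)-1,4,4,6-tetramethyl-1-(triethylsilyloxy)-2,3,3a,4,8,8a-hexahydroazulen-7(1H)-one
Conditions: TESOTf, 2,6-lutidine, CH2Cl2, −78 to 0 °C
Reagents that add atoms: triethylsilyl trifluoromethanesulfonate, CC[Si](CC)(CC)OS(=O)(=O)C(F)(F)F
Why: Silyl triflate silylation covers the hindered tertiary alcohol so that it survives the acidic conditions of steps 17 and 19.

Step 16
Reactants: 24 (1S,3aS,8aS)-1,4,4,6-tetramethyl-1-(triethylsilyloxy)-2,3,3a,4,8,8a-hexahydroazulen-7(1H)-one
Product: 25 (1S,3aS,7R,8aS)-1,4,4,6-tetramethyl-1-(triethylsilyloxy)-1,2,3,3a,4,7,8,8a-octahydroazulen-7-ol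
Conditions: (S)-2-methyl-CBS-oxazaborolidine (20 mol%), catecholborane, toluene, −78 °C
Reagents that add atoms: none
Why: CBS reduction gives 1,2-reduction of the α-methyl enone with the alkenyl arm as the large group; the (S)-catalyst is expected to give the (7R)-carbinol, which is also the product of hydride attack on the face of the ring-fusion hydrogens.

Step 17
Reactants: 25 (1S,3aS,7R,8aS)-1,4,4,6-tetramethyl-1-(triethylsilyloxy)-1,2,3,3a,4,7,8,8a-octahydroazulen-7-ol
Product: 27 ethyl 2-[(1S,3aS,5R,8aS)-1,4,4,6-tetramethyl-1-(triethylsilyloxy)-1,2,3,3a,4,5,8,8a-octahydroazulen-5-yl]acetate, via ketene acetal 26 (not isolated)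
Conditions: CH3C(OEt)3 (excess), EtCO2H (10 mol%), 140 °C, EtOH distilled off
Reagents that add atoms: triethyl orthoacetate, CCOC(C)(OCC)OCC
Why: Johnson–Claisen rearrangement: the suprafacial [3,3] shift forms the new C–C bond on the ring face that the oxygen leaves, so the C7 configuration is transferred to C5 next to the gem-dimethyl carbon while the alkene moves to its final trisubstituted position.

Step 18
Reactants: 27 ethyl 2-[(1S,3aS,5R,8aS)-1,4,4,6-tetramethyl-1-(triethylsilyloxy)-1,2,3,3a,4,5,8,8a-octahydroazulen-5-yl]acetate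
Product: 28 2-[(1S,3aS,5R,8aS)-1,4,4,6-tetramethyl-1-(triethylsilyloxy)-1,2,3,3a,4,5,8,8a-octahydroazulen-5-yl]acetaldehyde
Conditions: i-Bu2AlH (1.1 equiv), CH2Cl2, −78 °C; aq. potassium sodium tartrate
Reagents that add atoms: none
Why: Low-temperature i-Bu2AlH half-reduction of the ester stops at the tetrahedral aluminium acetal and gives the aldehyde on work-up; silyl ether and alkene are untouched.

**Union and end game**

Step 19
Reactants: 14 (4aS,8aS)-4a-methyl-6-[tri(propan-2-yl)silyloxy]-3,4,4a,7,8,8a-hexahydro-2H-chromen-2-one; 28 2-[(1S,3aS,5R,8aS)-1,4,4,6-tetramethyl-1-(triethylsilyloxy)-1,2,3,3a,4,5,8,8a-octahydroazulen-5-yl]acetaldehyde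
Product: 29 (4aS,8aS)-5-{1-hydroxy-2-[(1S,3aS,5R,8aS)-1,4,4,6-tetramethyl-1-(triethylsilyloxy)-1,2,3,3a,4,5,8,8a-octahydroazulen-5-yl]ethyl}-4a-methylhexahydro-2H-chromene-2,6(3H)-dione (mixture at the two new centres)
Conditions: BF3·OEt2 (1.5 equiv), CH2Cl2, −78 to −40 °C; aq. NaHCO3
Reagents that add atoms: none
Why: Mukaiyama aldol addition: the regio-defined silyl enol ether from step 7 reacts at the carbon next to the quaternary centre, a position a ketone enolate would not reach selectively; the two new centres need no control because both are reset in steps 20 and 21.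

Step 20
Reactants: 29 aldol adduct
Product: 31 (4aS,8aS)-4a-methyl-5-{2-[(1S,3aS,5R,8aS)-1,4,4,6-tetramethyl-1-(triethylsilyloxy)-1,2,3,3a,4,5,8,8a-octahydroazulen-5-yl]ethylidene}hexahydro-2H-chromene-2,6(3H)-dione (E/Z mixture), via mesylate 30 (not isolated)
Conditions: MsCl, Et3N, CH2Cl2, 0 °C; then DBU, rt
Reagents that add atoms: none
Why: Mesylation followed by E1cB elimination (aldol dehydration) gives the exocyclic enone; its geometry is irrelevant.

Step 21
Reactants: 31 exocyclic enone
Product: 32 (4aS,5S,8aS)-4a-methyl-5-{2-[(1S,3aS,5R,8aS)-1,4,4,6-tetramethyl-1-(triethylsilyloxy)-1,2,3,3a,4,5,8,8a-octahydroazulen-5-yl]ethyl}hexahydro-2H-chromene-2,6(3H)-dione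
Conditions: [(Ph3P)CuH]6 (0.5 equiv), toluene, H2O (2 equiv), rt; then DBU (0.2 equiv), rt
Reagents that add atoms: none
Why: Copper hydride conjugate reduction is selective for the enone over the lactone and the isolated trisubstituted alkene, and base equilibration of the α-carbon puts the side chain equatorial, cis to the angular methyl.

Step 22
Reactants: 32 saturated keto lactone
Product: 33 (4aS,5S,6R,8aS)-6-hydroxy-4a,6-dimethyl-5-{2-[(1S,3aS,5R,8aS)-1,4,4,6-tetramethyl-1-(triethylsilyloxy)-1,2,3,3a,4,5,8,8a-octahydroazulen-5-yl]ethyl}octahydro-2H-chromen-2-one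
Conditions: MeLi, CeCl3 (dried), THF, −78 °C
Reagents that add atoms: methylcerium dichloride (made in the flask from MeLi and CeCl3), C[Ce](Cl)Cl
Why: Organocerium 1,2-addition is non-basic and ketone-selective over the lactone at −78 °C; the syn-axial angular methyl blocks axial attack, so methyl enters equatorially and the hydroxyl ends axial, cis to the angular methyl.

Step 23
Reactants: 33 silyl-protected hydroxy lactone
Product: 34 (4aS,5S,6R,8aS)-6-hydroxy-5-{2-[(1S,3aS,5R,8aS)-1-hydroxy-1,4,4,6-tetramethyl-1,2,3,3a,4,5,8,8a-octahydroazulen-5-yl]ethyl}-4a,6-dimethyloctahydro-2H-chromen-2-one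
Conditions: Bu4NF, THF, rt to 40 °C
Reagents that add atoms: none
Why: Fluoride desilylation removes the tertiary triethylsilyl ether; the lactone and the tertiary alcohols are stable.

Step 24
Reactants: 34 dihydroxy lactone
Product: 35 (2S,4aS,5S,6R,8aS)-5-{2-[(1S,3aS,5R,8aS)-1-hydroxy-1,4,4,6-tetramethyl-1,2,3,3a,4,5,8,8a-octahydroazulen-5-yl]ethyl}-4a,6-dimethyloctahydro-2H-chromene-2,6-diol (target)
Conditions: i-Bu2AlH (4 equiv), CH2Cl2, −78 °C; aq. potassium sodium tartrate
Reagents that add atoms: none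
Why: i-Bu2AlH half-reduction of the δ-lactone stops at the aluminium lactolate at −78 °C and work-up gives the lactol; the excess reagent allows for the two free hydroxyl groups.

**Compound list**

1 | pent-4-yn-1-ol | C#CCCCO | starting material
2 | alkenylalane from carboalumination of 1 (O- and C-bound AlMe2) | C[Al](C)OCCC/C(C)=C/[Al](C)C | intermediate
3 | (4E)-5-iodo-4-methylpent-4-en-1-ol | OCCC/C(C)=C/I | intermediate
4 | (4E)-6-ethoxy-4-methylhepta-4,6-dien-1-ol | CCOC(=C)/C=C(C)/CCCO | intermediate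
5 | (3E)-7-hydroxy-4-methylhept-3-en-2-one | CC(=O)/C=C(C)/CCCO | intermediate
6 | (4E)-4-methyl-6-oxohept-4-enoic acid | CC(=O)/C=C(C)/CCC(O)=O | intermediate
7 | (4E)-N-methoxy-N,4-dimethyl-6-oxohept-4-enamide | CON(C)C(=O)CC/C(C)=C/C(C)=O | intermediate
8 | (4E)-N-methoxy-N,4-dimethyl-6-[tri(propan-2-yl)silyloxy]hepta-4,6-dienamide | CON(C)C(=O)CC/C(C)=C/C(=C)O[Si](C(C)C)(C(C)C)C(C)C | intermediate
9 | (6E)-6-methyl-8-[tri(propan-2-yl)silyloxy]nona-1,6,8-trien-3-one | C=CC(=O)CC/C(C)=C/C(=C)O[Si](C(C)C)(C(C)C)C(C)C | intermediate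
10 | (3aS,7aR)-3a-methyl-5-[tri(propan-2-yl)silyloxy]-2,3,3a,6,7,7a-hexahydro-1H-inden-1-one | C[C@@]12CCC(=O)[C@@H]1CCC(O[Si](C(C)C)(C(C)C)C(C)C)=C2 | intermediate
11 | ring-fusion α-hydroperoxide of 10 (drawn cis-fused; either epimer fragments to 12) | C[C@@]12CCC(=O)[C@]1(OO)CCC(O[Si](C(C)C)(C(C)C)C(C)C)=C2 | intermediate
12 | 3-[(1S)-1-methyl-6-oxo-3-[tri(propan-2-yl)silyloxy]cyclohex-2-en-1-yl]propanoic acid | OC(=O)CC[C@@]1(C)C=C(O[Si](C(C)C)(C(C)C)C(C)C)CCC1=O | intermediate
13 | 3-[(1S,6S)-6-hydroxy-1-methyl-3-[tri(propan-2-yl)silyloxy]cyclohex-2-en-1-yl]propanoic acid (OH cis to methyl) | OC(=O)CC[C@@]1(C)C=C(O[Si](C(C)C)(C(C)C)C(C)C)CC[C@@H]1O | intermediate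
14 | (4aS,8aS)-4a-methyl-6-[tri(propan-2-yl)silyloxy]-3,4,4a,7,8,8a-hexahydro-2H-chromen-2-one | C[C@@]12CCC(=O)O[C@H]1CCC(O[Si](C(C)C)(C(C)C)C(C)C)=C2 | intermediate
15 | 2,4,4-trimethylcyclohex-2-en-1-one | CC1=CC(C)(C)CCC1=O | starting material
16 | 2,4,4-trimethylcyclohexa-2,5-dien-1-one | CC1=CC(C)(C)C=CC1=O | intermediate
17 | alkylzinc dienolate from conjugate addition to 16 | CC1=CC(C)(C)[C@@H](CCC2(C)OCCO2)C=C1O[Zn]CCC1(C)OCCO1 | intermediate
18 | trimethyl{[(3S)-4,4,6-trimethyl-3-[2-(2-methyl-1,3-dioxolan-2-yl)ethyl]cyclohexa-1,5-dien-1-yl]oxy}silane | CC1=CC(C)(C)[C@@H](CCC2(C)OCCO2)C=C1O[Si](C)(C)C | intermediate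
19 | 1-(trimethylsilyloxy)bicyclo[4.1.0]hept-2-ene from 18 (cyclopropane centres not specified; lost in the same step) | CC1=CC(C)(C)[C@@H](CCC2(C)OCCO2)C3CC13O[Si](C)(C)C | intermediate
20 | (5R)-6-chloro-2,4,4-trimethyl-5-[2-(2-methyl-1,3-dioxolan-2-yl)ethyl]cyclohept-2-en-1-one (chloride centre not specified) | CC1=CC(C)(C)[C@@H](CCC2(C)OCCO2)C(Cl)CC1=O | intermediate
21 | (5S)-2,4,4-trimethyl-5-[2-(2-methyl-1,3-dioxolan-2-yl)ethyl]cyclohepta-2,6-dien-1-one | CC1=CC(C)(C)[C@@H](CCC2(C)OCCO2)C=CC1=O | intermediate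
22 | (5S)-2,4,4-trimethyl-5-(3-oxobutyl)cyclohepta-2,6-dien-1-one | CC1=CC(C)(C)[C@@H](CCC(C)=O)C=CC1=O | intermediate
23 | (1S,3aS,8aS)-1-hydroxy-1,4,4,6-tetramethyl-2,3,3a,4,8,8a-hexahydroazulen-7(1H)-one | CC1=CC(C)(C)[C@H]2CC[C@](C)(O)[C@H]2CC1=O | intermediate
24 | (1S,3aS,8aS)-1,4,4,6-tetramethyl-1-(triethylsilyloxy)-2,3,3a,4,8,8a-hexahydroazulen-7(1H)-one | CC1=CC(C)(C)[C@H]2CC[C@](C)(O[Si](CC)(CC)CC)[C@H]2CC1=O | intermediate
25 | (1S,3aS,7R,8aS)-1,4,4,6-tetramethyl-1-(triethylsilyloxy)-1,2,3,3a,4,7,8,8a-octahydroazulen-7-ol | CC1=CC(C)(C)[C@H]2CC[C@](C)(O[Si](CC)(CC)CC)[C@H]2C[C@H]1O | intermediate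
26 | ketene ethyl acetal of 25 (1-ethoxyvinyl ether) | CC1=CC(C)(C)[C@H]2CC[C@](C)(O[Si](CC)(CC)CC)[C@H]2C[C@H]1OC(=C)OCC | intermediate
27 | ethyl 2-[(1S,3aS,5R,8aS)-1,4,4,6-tetramethyl-1-(triethylsilyloxy)-1,2,3,3a,4,5,8,8a-octahydroazulen-5-yl]acetate | CC1=CC[C@H]2[C@H](CC[C@]2(C)O[Si](CC)(CC)CC)C(C)(C)[C@@H]1CC(=O)OCC | intermediate
28 | 2-[(1S,3aS,5R,8aS)-1,4,4,6-tetramethyl-1-(triethylsilyloxy)-1,2,3,3a,4,5,8,8a-octahydroazulen-5-yl]acetaldehyde | CC1=CC[C@H]2[C@H](CC[C@]2(C)O[Si](CC)(CC)CC)C(C)(C)[C@@H]1CC=O | intermediate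
29 | aldol adduct of 14 and 28 (carbinol carbon and adjacent ring carbon as mixture) | CC1=CC[C@H]2[C@H](CC[C@]2(C)O[Si](CC)(CC)CC)C(C)(C)[C@@H]1CC(O)C3C(=O)CC[C@@H]4OC(=O)CC[C@@]34C | intermediate
30 | methanesulfonate of 29 | CC1=CC[C@H]2[C@H](CC[C@]2(C)O[Si](CC)(CC)CC)C(C)(C)[C@@H]1CC(OS(C)(=O)=O)C3C(=O)CC[C@@H]4OC(=O)CC[C@@]34C | intermediate
31 | exocyclic enone (E/Z mixture) | CC1=CC[C@H]2[C@H](CC[C@]2(C)O[Si](CC)(CC)CC)C(C)(C)[C@@H]1CC=C3C(=O)CC[C@@H]4OC(=O)CC[C@@]34C | intermediate
32 | (4aS,5S,8aS)-keto lactone with equatorial side chain | CC1=CC[C@H]2[C@H](CC[C@]2(C)O[Si](CC)(CC)CC)C(C)(C)[C@@H]1CC[C@@H]3C(=O)CC[C@@H]4OC(=O)CC[C@@]34C | intermediate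
33 | (4aS,5S,6R,8aS)-6-hydroxy-4a,6-dimethyl lactone, triethylsilyl ether | CC1=CC[C@H]2[C@H](CC[C@]2(C)O[Si](CC)(CC)CC)C(C)(C)[C@@H]1CC[C@@H]3[C@](C)(O)CC[C@@H]4OC(=O)CC[C@@]34C | intermediate
34 | (4aS,5S,6R,8aS)-6-hydroxy-5-{2-[(1S,3aS,5R,8aS)-1-hydroxy-1,4,4,6-tetramethyl-1,2,3,3a,4,5,8,8a-octahydroazulen-5-yl]ethyl}-4a,6-dimethyloctahydro-2H-chromen-2-one | CC1=CC[C@H]2[C@H](CC[C@]2(C)O)C(C)(C)[C@@H]1CC[C@@H]3[C@](C)(O)CC[C@@H]4OC(=O)CC[C@@]34C | intermediate
35 | (2S,4aS,5S,6R,8aS)-5-{2-[(1S,3aS,5R,8aS)-1-hydroxy-1,4,4,6-tetramethyl-1,2,3,3a,4,5,8,8a-octahydroazulen-5-yl]ethyl}-4a,6-dimethyloctahydro-2H-chromene-2,6-diol | CC1=CC[C@H]2[C@H](CC[C@]2(C)O)C(C)(C)[C@@H]1CC[C@H]1[C@]2(C)CC[C@@H](O)O[C@H]2CC[C@@]1(C)O | target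

**Step count and risks**

Total steps: 24. Longest linear sequence: 15 steps (steps 1–9 then 19–24; the branch through steps 10–18 then 19–24 is equally long).

Steps most likely to fail:

Step 7 (Proposed new method). What may go wrong: insufficient facial selectivity at the dienophile, competition from the uncatalysed cyclisation, or an endo/exo ratio too low to give 12 in high enantiomeric purity after step 8. Fallback with known chemistry, setting out from 9: warming 9 in toluene with BHT at 40 °C should give racemic cis-3a-methyl-5-[tri(propan-2-yl)silyloxy]-2,3,3a,6,7,7a-hexahydro-1H-inden-1-one F1 by the known uncatalysed intramolecular Diels–Alder reaction of a nona-1,6,8-trien-3-one. The conditions of step 8 would convert it into racemic 3-[1-methyl-6-oxo-3-[tri(propan-2-yl)silyloxy]cyclohex-2-en-1-yl]propanoic acid F2, which is resolved by crystallisation with 1-phenylethylamine as the salt 1-phenylethanaminium 3-[(1S)-1-methyl-6-oxo-3-[tri(propan-2-yl)silyloxy]cyclohex-2-en-1-yl]propanoate F3, using whichever amine enantiomer gives the less soluble salt of the wanted acid. Liberation with aqueous citric acid returns to the route at 12.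

Step 8. What may go wrong: oxygenation at the CH2 α-carbon instead of the ring-fusion carbon, over-oxidation of the product ketone, or loss of the silyl enol ether to alkoxide. Fallback, setting out from 10: KN(SiMe3)2 (0.95 equiv) in THF at 0 °C, to equilibrate to the ring-fusion enolate, followed by 3-phenyl-2-(phenylsulfonyl)oxaziridine at −78 °C should give the ring-fusion α-hydroxy ketone (3aS,7aS)-7a-hydroxy-3a-methyl-5-[tri(propan-2-yl)silyloxy]-2,3,3a,6,7,7a-hexahydro-1H-inden-1-one F4, whose carbinol epimer would serve equally. NaIO4 in aqueous THF then cleaves the α-ketol between the carbonyl and carbinol carbons and returns to the route at 12.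

Step 14. What may go wrong: simple reduction of the dienone instead of cyclisation, or poor control of the carbinol configuration. Fallback, setting out from 22: TBSOTf and Et3N in CH2Cl2 at −78 °C convert the methyl ketone into its silyl enol ether (5S)-5-{3-[tert-butyl(dimethyl)silyloxy]but-3-en-1-yl}-2,4,4-trimethylcyclohepta-2,6-dien-1-one F5, the internal enol ether regioisomer serving equally. Fe(acac)3 (cat.) and PhSiH3 in EtOH/ethylene glycol at 60 °C then transfer a hydrogen atom to the enol ether; the tertiary α-silyloxy radical adds 5-exo to the β-carbon of the disubstituted enone arm and should give the silyl-protected bicyclic enone (1S,3aS,8aS)-1-[tert-butyl(dimethyl)silyloxy]-1,4,4,6-tetramethyl-2,3,3a,4,8,8a-hexahydroazulen-7(1H)-one F6 after reduction and protonation of the enolate radical. If the carbinol epimers form together they are separated at this stage, and Bu4NF returns to the route at 23.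

Further compounds
F1 | step 7 | racemic cis-3a-methyl-5-[tri(propan-2-yl)silyloxy]-2,3,3a,6,7,7a-hexahydro-1H-inden-1-one | CC12CCC(=O)C1CCC(O[Si](C(C)C)(C(C)C)C(C)C)=C2
F2 | step 7 | racemic 3-[1-methyl-6-oxo-3-[tri(propan-2-yl)silyloxy]cyclohex-2-en-1-yl]propanoic acid | OC(=O)CCC1(C)C=C(O[Si](C(C)C)(C(C)C)C(C)C)CCC1=O
F3 | step 7 | 1-phenylethanaminium 3-[(1S)-1-methyl-6-oxo-3-[tri(propan-2-yl)silyloxy]cyclohex-2-en-1-yl]propanoate (amine drawn without its configuration) | CC([NH3+])c1ccccc1.[O-]C(=O)CC[C@@]1(C)C=C(O[Si](C(C)C)(C(C)C)C(C)C)CCC1=O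
F4 | step 8 | (3aS,7aS)-7a-hydroxy-3a-methyl-5-[tri(propan-2-yl)silyloxy]-2,3,3a,6,7,7a-hexahydro-1H-inden-1-one | C[C@@]12CCC(=O)[C@]1(O)CCC(O[Si](C(C)C)(C(C)C)C(C)C)=C2
F5 | step 14 | (5S)-5-{3-[tert-butyl(dimethyl)silyloxy]but-3-en-1-yl}-2,4,4-trimethylcyclohepta-2,6-dien-1-one | CC1=CC(C)(C)[C@@H](CCC(=C)O[Si](C)(C)C(C)(C)C)C=CC1=O
F6 | step 14 | (1S,3aS,8aS)-1-[tert-butyl(dimethyl)silyloxy]-1,4,4,6-tetramethyl-2,3,3a,4,8,8a-hexahydroazulen-7(1H)-one | CC1=CC(C)(C)[C@H]2CC[C@](C)(O[Si](C)(C)C(C)(C)C)[C@H]2CC1=O
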